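## Analysis of the target

Target **20** is a cyclohex-4-ene with four ring stereocentres. The atom numbering used for every intermediate is: C1 carries the (E)-hept-1-enyl group (alkene carbons C1′ and C2′), C2 and C6 carry the N-isobutylcarboxamides, C3 carries pentyl, and C4=C5 is the ring alkene. C1–C3 are contiguous and C6 flanks C1 on the other side. The two amides and the pentyl group share one ring face and the heptenyl group takes the other, so C1 is trans to both neighbours, C2/C3 are cis and C2/C6 are cis-1,3 (C1 R, C2 R, C3 R, C6 S).

The sensitive sites are C6–H (allylic and α to an amide, so base can epimerise it or pull C4=C5 into conjugation), the epimerisable C2–H, two amide N–H groups, and the 1,5-diene C2′=C1′–C1–C6–C5=C4, a latent Cope substrate at high temperature. The difficulty is that all four centres are carbon-substituted with a mixed cis/trans pattern, there is no ring heteroatom to steer reagents, and the ring alkene has to end between C4 and C5, not next to a carbonyl. Formally the molecule is the endo [4+2] dimer of N-isobutyl-(2E,4E)-deca-2,4-dienamide, but a direct dimerisation would control neither regiochemistry nor absolute configuration.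

The strategy rests on one feature: the carbonyl on C2, C2, C3 and C4=C5 form a γ,δ-unsaturated acid, the retron of an ester-enolate Claisen rearrangement. Joining the implied allylic oxygen on C5 to that carbonyl gives a δ-lactone whose other ring atoms are C1 and C6, so both remaining stereocentres sit on a six-membered ring where they can be set by standard means.

## Retrosynthetic reasoning

**C2 amide (20 ⇒ 19 + 8).** The C2 carboxamide C–N bond is cut last. Both amides are identical, but only the C6 amide is wanted early, so the C2 carboxyl stays free to serve as the lactone carbonyl. The forward step is an amide coupling of a hindered acid under weakly basic conditions.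

**C2–C3 bond (19 ⇒ 16).** This is the key disconnection. Cutting C2–C3 and reconnecting the carboxyl oxygen to C5 turns the cyclohexene into lactone **16**, whose C5 substituent is an (E)-hept-1-enyl group made of C4, C3 and the pentyl chain. Forward, the silyl ketene acetal **17** must rearrange with C2–C3 formation and O–C5 cleavage. The cut is placed here because it is the only bond whose formation sets C2 and C3, places the alkene and closes the carbocycle in one event. C1 and C6 are carried through unchanged, and the lactone geometry leaves only one transition-state topology.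

**C1–C1′ bond (16 ⇒ 12 + 15).** In **16** C1 is β to the lactone carbonyl, so the heptenyl group is removed as a conjugate-addition nucleophile, leaving unsaturated lactone **12**. A stoichiometric alkenylcopper reagent would meet an N–H and an acidic C6–H and would rely on substrate bias alone. A rhodium-catalysed addition of boronic acid **15** tolerates both and adds a chiral ligand as a second control element. The forward step must deliver the group to C1 anti to the C6 amide and keep the (E) geometry. **15** comes from **13** by hydroboration, which fixes that geometry.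

**C1=C2 alkene (12 ⇒ 11).** The lactone alkene is opened by a metathesis disconnection to acrylate **11**. The ring then forms from an ester and a vinyl group already in place, and no stereocentre is involved.

**Ester C–O (11 ⇒ 9 + 10).** Removing the acryloyl group gives hydroxy amide **9**; the forward step is a plain O-acylation.

**Amide exchange (9 ⇒ 7 + 8).** The C6 isobutylamide is traced to the acyl oxazolidinone **7**. Installing the amide here, before the lactone exists, avoids any later aminolysis in the presence of a lactone and returns auxiliary **1**.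

**C6–C5 bond (7 ⇒ 3 + 4, 3 ⇒ 1 + 2).** The C6–C5 bond with its syn hydroxy/vinyl pattern is an auxiliary-controlled aldol between enal **4** and the dienolate of crotonyl imide **3**. The conjugated imide **3** is used because γ-deprotonation gives the same dienolate that a but-3-enoyl imide would, and **3** is the stable isomer made directly from **1** and **2**. The syn adduct maps onto the trans C6/C5 relationship of the lactone, and the (R)-auxiliary gives the required absolute configuration.

## Alternatives that were turned down

**Alternative 1: cyclobutene ring-rearrangement metathesis.**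
- Disconnection: both alkenes, C4=C5 and C1′=C2′, back to the cis-cyclobutene diester A2 and hept-1-ene A3.
- Forward key step: a ruthenium alkylidene opens the strained cyclobutene C5=C1′ bond, the C3 vinyl group closes onto C5, and A3 caps C1′, giving diester A1.
- For: strain release drives the step, the ring and both alkenes form in one flask, and the trans C1/C6 relationship is inherited from the cis-cyclobutene. On one point it is stronger: both carboxyls sit at the same ester level, so the two identical amides could be made in one operation, where the chosen route forms them in two separate steps.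
- Against: C2 and C3 would have to be built by acyclic control on a side chain next to a strained ring. The opened carbene has two termini, and closure of the C3 vinyl group onto C1′ gives a cyclopentene in direct competition with the six-membered ring. The cross-metathesis cap gives no firm control of C1′=C2′ geometry and competes with oligomerisation.
- Comparison: the chosen route fixes the (E)-heptenyl geometry by alkyne hydroboration, and its ring closure is unimolecular with one possible regiochemistry.

**Alternative 2: palladium π-allyl closure of C1–C6.**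
- Disconnection: the C1–C6 bond, back to the acyclic allylic carbonate A5, which carries a C5=C6 alkylidene malonate.
- Forward key step: zerovalent palladium (for example Pd(PPh3)4) ionises the C1 carbonate, and the γ-deprotonated alkylidene malonate attacks C1 through C6, giving the geminal diester A4 with the alkene at C4=C5.
- For: double inversion gives dependable net retention at C1, the conditions are mild and nearly neutral, and the C2 amide is already present. On mildness and on certainty at C1 it is at least as strong as the chosen route.
- Against: C6 is formed as a quaternary diester, so its configuration is not set by the key step. The later dealkoxycarbonylation passes through an allylic ester enolate that can protonate on either face or move the alkene into conjugation, and an amidation still follows. A5 needs three contiguous acyclic stereocentres (C1–C3) made beforehand, and the C2 amide can intercept the π-allyl terminus C2′.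
- Comparison: the chosen rearrangement sets C2 and C3 together with the ring and leaves a defined C6 amide.

**Alternative 3: palladium enolate alkenylation closing C5–C6.**
- Disconnection: the C5–C6 bond, back to the (Z)-vinyl iodide A7.
- Forward key step: zerovalent palladium inserts into the C5–I bond and couples with the C6 ester enolate, giving ethyl ester A6.
- For: the position and cis geometry of C4=C5 are fixed by a stable functional group and no high-temperature step is needed. On those two points it is stronger than a thermal sigmatropic shift.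
- Against: the strong base meets a free N–H and the C2–H. The product is a β,γ-unsaturated ester whose C6–H is more acidic than in A7, so epimerisation and conjugation threaten under the reaction conditions. The C1–C3 triad and the (Z)-iodide must be assembled acyclically, and the hindered ester still has to be exchanged for the amide.
- Comparison: the chosen route has the C6 carboxyl as an N-deprotonated (or N-silylated) amide during the base step, which removes this acidity, and C2/C3 follow stereospecifically from ring geometry.

Key step: step 8

Assumption: in the silylated intermediates the secondary amide is drawn as its N-silyl form; the O-silyl imidate tautomer would react in the same way.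

## Route

Step 1
Reactants: 1 (4R)-4-benzyl-1,3-oxazolidin-2-one; 2 (2E)-but-2-enoyl chloride
Product: 3 (4R)-4-benzyl-3-[(2E)-but-2-enoyl]-1,3-oxazolidin-2-one
Conditions: n-BuLi, THF, −78 °C; then 2, −78 → 0 °C
Reagents that add atoms: none
Why: N-acylation of the lithiated carbamate nitrogen by the acid chloride (standard Evans imide formation); no stereocentre is formed and the benzyl-bearing centre is untouched.

Step 2
Reactants: 3 (4R)-4-benzyl-3-[(2E)-but-2-enoyl]-1,3-oxazolidin-2-one; 4 (2E)-oct-2-enal
Product: 7 (4R)-4-benzyl-3-[(2R,3S,4E)-2-ethenyl-3-hydroxydec-4-enoyl]-1,3-oxazolidin-2-one, via dibutylboron dienolate 5 (not isolated), via boron aldolate 6 (not isolated)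
Conditions: Bu2BOTf, Et3N, CH2Cl2, −78 → 0 °C; 4, −78 → 0 °C; pH 7 buffer (NaH2PO4/Na2HPO4), MeOH, 30% H2O2, 0 °C
Reagents that add atoms: none
Why: Evans boron aldol through a dienolate: soft enolisation removes a γ-proton of 3 to give the (Z)-dienolate 5, which adds through its α-carbon to the aldehyde carbonyl in a Zimmerman–Traxler chair with the auxiliary dipole-opposed. This should give the syn α-vinyl β-hydroxy imide, the (R)-benzyl auxiliary setting C6 and C5 as (2R,3S) of the acyl chain; the vinyl group is the latent lactone alkene.

Step 3
Reactants: 7 (4R)-4-benzyl-3-[(2R,3S,4E)-2-ethenyl-3-hydroxydec-4-enoyl]-1,3-oxazolidin-2-one; 8 2-methylpropan-1-amine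
Product: 9 (2R,3S,4E)-2-ethenyl-3-hydroxy-N-(2-methylpropyl)dec-4-enamide
Conditions: AlMe3, CH2Cl2, 0 °C → rt; aq. potassium sodium tartrate
Reagents that add atoms: none
Why: Weinreb-type aminolysis of the acyl oxazolidinone by the aluminium amide formed from AlMe3 and 8; the aluminium alkoxide at the β-oxygen directs attack to the exocyclic carbonyl. The reagent is weakly basic, which should spare the α-vinyl centre from retro-aldol cleavage and conjugation; both stereocentres are untouched.

Step 4
Reactants: 9 (2R,3S,4E)-2-ethenyl-3-hydroxy-N-(2-methylpropyl)dec-4-enamide; 10 prop-2-enoyl chloride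
Product: 11 (3R,4S,5E)-3-[(2-methylpropyl)carbamoyl]undeca-1,5-dien-4-yl prop-2-enoate
Conditions: iPr2NEt, CH2Cl2, −20 → 0 °C
Reagents that add atoms: none
Why: O-acylation of the secondary allylic alcohol by an acid chloride with a hindered amine; the amide N–H is far less nucleophilic, and low temperature with a weak base should prevent β-elimination of the new acyloxy group.

Step 5
Reactants: 11 (3R,4S,5E)-3-[(2-methylpropyl)carbamoyl]undeca-1,5-dien-4-yl prop-2-enoate
Product: 12 (2S,3R)-2-[(1E)-hept-1-en-1-yl]-N-(2-methylpropyl)-6-oxo-3,6-dihydro-2H-pyran-3-carboxamide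
Conditions: second-generation Grubbs catalyst (H2IMes)(PCy3)Cl2Ru=CHPh (5 mol %), CH2Cl2 (5 mM), 40 °C
Reagents that add atoms: none
Why: ring-closing metathesis of the acrylate with the terminal vinyl group forms the six-membered α,β-unsaturated lactone (the C1=C2 bond). Initiation at the monosubstituted vinyl group and six-ring closure should outpace any engagement of the internal (E)-alkene, as is usual for acrylates of alkenyl-substituted homoallylic alcohols; no stereocentre is touched.

Step 6
Reactants: 13 hept-1-yne
Product: 15 [(1E)-hept-1-en-1-yl]boronic acid, via benzodioxaborole ester 14 (not isolated)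
Conditions: catecholborane, neat, 70 °C; then H2O, rt
Reagents that add atoms: catecholborane, B1Oc2ccccc2O1; water, O
Why: syn hydroboration of the terminal alkyne puts boron on the terminal carbon and gives the (E)-alkenylboronate 14 stereospecifically; hydrolysis frees the boronic acid.

Step 7
Reactants: 12 (2S,3R)-2-[(1E)-hept-1-en-1-yl]-N-(2-methylpropyl)-6-oxo-3,6-dihydro-2H-pyran-3-carboxamide; 15 [(1E)-hept-1-en-1-yl]boronic acid
Product: 16 (2S,3R,4R)-2,4-di[(1E)-hept-1-en-1-yl]-N-(2-methylpropyl)-6-oxooxane-3-carboxamide
Conditions: [Rh(OH)((R)-BINAP)]2 (3 mol %), 1,4-dioxane/H2O (10:1), 50 °C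
Reagents that add atoms: none
Why: Hayashi–Miyaura 1,4-addition: the alkenyl group passes from boron to hydroxorhodium with retention of geometry, adds syn across C1=C2, and water protonates C2; the medium tolerates the N–H and the acidic C6–H. The new C1 centre is set by the (R)-BINAP complex, chosen by analogy with cyclohex-2-enone, where it leads to the (R)-3-substituted ketone. Approach anti to the adjacent C6 amide reinforces this, so heptenyl should end trans to the amide and cis to the C5 alkenyl group.

Step 8
Reactants: 16 (2S,3R,4R)-2,4-di[(1E)-hept-1-en-1-yl]-N-(2-methylpropyl)-6-oxooxane-3-carboxamide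
Product: 19 (1R,2R,5S,6R)-6-[(1E)-hept-1-en-1-yl]-5-[(2-methylpropyl)carbamoyl]-2-pentylcyclohex-3-ene-1-carboxylic acid, via bis-silyl ketene acetal 17 (not isolated), via silyl ester 18 (not isolated)
Conditions: Me3SiCl, then LiN(SiMe3)2, THF, −78 °C → rt; PhMe, 100 °C; then 1 M HCl, THF, rt
Reagents that add atoms: none
Why: Ireland–Claisen rearrangement run as a lactone ring contraction, a known reaction type for δ-lactones that carry an alkenyl group on the oxygen-bearing carbon. The amide base first takes the N–H proton, so that the C6 carboxamide, as amidate or N-silyl amide, offers no acidic α-proton and cannot trigger β-elimination of the ring oxygen; it then takes a C2 proton, and silylation gives ketene acetal 17. On heating, C2 bonds to C3 while O–C5 breaks in a concerted [3,3] shift to silyl ester 18 with the alkene at C4=C5, and acidic work-up frees 19. The carbocycle is closed by this C2–C3 bond: because only C1 and C6 link the termini, the six-atom array can only be a boat, with C2 and C5 as bridgeheads of a bicyclo[2.2.2]octane-like transition state and suprafacial bonding on both components. C2 is controlled by the C5 configuration: the new bond forms on the ketene acetal face that carries the C5 alkenyl group, which leaves the carboxyl on the ring face of the C6 amide (trans to that alkenyl group in 16) and opposite the C1 heptenyl group (cis to it in 16). C3 is controlled by the (E) geometry of the migrating alkene, which in the boat turns pentyl away from the C1–C6 bridge toward the carboxyl, hence cis to it. The diastereoselectivity needed is therefore structural (no chair is available), the site of enolisation rests on the N–H versus C2–H versus C6–H acidity order, and C1 and C6 are not touched. The bath is held at or below 110 °C so that the 1,5-diene C2′=C1′–C1–C6–C5=C4 of the product does not enter a Cope rearrangement.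

Step 9
Reactants: 19 (1R,2R,5S,6R)-6-[(1E)-hept-1-en-1-yl]-5-[(2-methylpropyl)carbamoyl]-2-pentylcyclohex-3-ene-1-carboxylic acid; 8 2-methylpropan-1-amine
Product: 20 (1R,2R,3S,6R)-2-[(1E)-hept-1-en-1-yl]-N1,N3-bis(2-methylpropyl)-6-pentylcyclohex-4-ene-1,3-dicarboxamide
Conditions: iPrN=C=NiPr, HOAt, CH2Cl2, 0 °C → rt
Reagents that add atoms: none
Why: carbodiimide coupling with HOAt as acyl-transfer catalyst joins the hindered C2 acid to an unhindered primary amine under weakly basic conditions that should spare C2–H and the allylic C6–H. Because both amide groups are identical, any transient engagement of the cis C6 amide with the activated acid is opened by 8 to the same bis-amide.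

## Compound list

1 | (4R)-4-benzyl-1,3-oxazolidin-2-one | O=C1N[C@H](Cc2ccccc2)CO1 | starting material
2 | (2E)-but-2-enoyl chloride | C/C=C/C(=O)Cl | starting material
3 | (4R)-4-benzyl-3-[(2E)-but-2-enoyl]-1,3-oxazolidin-2-one | C/C=C/C(=O)N1[C@H](Cc2ccccc2)COC1=O | intermediate
4 | (2E)-oct-2-enal | CCCCC/C=C/C=O | starting material
5 | dibutylboron dienolate, (4R)-4-benzyl-3-[(1Z)-1-[(dibutylboranyl)oxy]buta-1,3-dien-1-yl]-1,3-oxazolidin-2-one | C=C/C=C(\OB(CCCC)CCCC)N1[C@H](Cc2ccccc2)COC1=O | intermediate
6 | boron aldolate, the O-dibutylboranyl derivative of 7 | C=C[C@@H](C(=O)N1[C@H](Cc2ccccc2)COC1=O)[C@@H](OB(CCCC)CCCC)/C=C/CCCCC | intermediate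
7 | (4R)-4-benzyl-3-[(2R,3S,4E)-2-ethenyl-3-hydroxydec-4-enoyl]-1,3-oxazolidin-2-one | C=C[C@@H](C(=O)N1[C@H](Cc2ccccc2)COC1=O)[C@@H](O)/C=C/CCCCC | intermediate
8 | 2-methylpropan-1-amine (isobutylamine) | CC(C)CN | starting material
9 | (2R,3S,4E)-2-ethenyl-3-hydroxy-N-(2-methylpropyl)dec-4-enamide | C=C[C@@H](C(=O)NCC(C)C)[C@@H](O)/C=C/CCCCC | intermediate
10 | prop-2-enoyl chloride | C=CC(=O)Cl | starting material
11 | (3R,4S,5E)-3-[(2-methylpropyl)carbamoyl]undeca-1,5-dien-4-yl prop-2-enoate | C=C[C@@H](C(=O)NCC(C)C)[C@@H](OC(=O)C=C)/C=C/CCCCC | intermediate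
12 | (2S,3R)-2-[(1E)-hept-1-en-1-yl]-N-(2-methylpropyl)-6-oxo-3,6-dihydro-2H-pyran-3-carboxamide | O=C1C=C[C@@H](C(=O)NCC(C)C)[C@H](/C=C/CCCCC)O1 | intermediate
13 | hept-1-yne | CCCCCC#C | starting material
14 | 2-[(1E)-hept-1-en-1-yl]-1,3,2-benzodioxaborole | CCCCC/C=C/B1Oc2ccccc2O1 | intermediate
15 | [(1E)-hept-1-en-1-yl]boronic acid | CCCCC/C=C/B(O)O | intermediate
16 | (2S,3R,4R)-2,4-di[(1E)-hept-1-en-1-yl]-N-(2-methylpropyl)-6-oxooxane-3-carboxamide (key-step precursor; C1 heptenyl cis to C5 alkenyl, C6 amide trans to both) | CCCCC/C=C/[C@H]1CC(=O)O[C@@H](/C=C/CCCCC)[C@@H]1C(=O)NCC(C)C | intermediate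
17 | bis-silyl ketene acetal of 16: trimethylsilyl ketene acetal at the lactone carbonyl and N-trimethylsilyl amide, stereocentres as in 16 | CCCCC/C=C/[C@H]1C=C(O[Si](C)(C)C)O[C@@H](/C=C/CCCCC)[C@@H]1C(=O)N(CC(C)C)[Si](C)(C)C | intermediate
18 | trimethylsilyl ester of 19 with N-trimethylsilyl amide, stereocentres as in 19 | CCCCC/C=C/[C@H]1[C@H](C(=O)O[Si](C)(C)C)[C@H](CCCCC)C=C[C@@H]1C(=O)N(CC(C)C)[Si](C)(C)C | intermediate
19 | (1R,2R,5S,6R)-6-[(1E)-hept-1-en-1-yl]-5-[(2-methylpropyl)carbamoyl]-2-pentylcyclohex-3-ene-1-carboxylic acid (key-step product) | CCCCC/C=C/[C@H]1[C@H](C(=O)O)[C@H](CCCCC)C=C[C@@H]1C(=O)NCC(C)C | intermediate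
20 | (1R,2R,3S,6R)-2-[(1E)-hept-1-en-1-yl]-N1,N3-bis(2-methylpropyl)-6-pentylcyclohex-4-ene-1,3-dicarboxamide | CCCCC/C=C/[C@H]1[C@H](C(=O)NCC(C)C)[C@H](CCCCC)C=C[C@@H]1C(=O)NCC(C)C | target

## Step count and least certain steps

Total: 9 steps. Longest linear sequence: 8 steps (1, 2, 3, 4, 5, 7, 8, 9); step 6 is a one-step side branch.

**Step 8 (key step).** The rearrangement through the boat may be slower than loss of the trimethylsilyl ketene acetal, because the reactive conformer holds the C5 alkenyl, C1 heptenyl and C6 amide groups all pseudo-axial. The acetal can be lost by silyl migration to carbon, by reversion to 16 on work-up, or by base-induced opening across C6–C5 while lithium amide is still present.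

The fallback sets out from 16 and returns at 19. It replaces deprotonation by Lewis-acid soft enolisation, so no anionic enolate or free amide base is ever present, and it uses a silyl group that survives prolonged heating. tert-Butyldimethylsilyl triflate and Et3N in toluene at room temperature should give the bis(tert-butyldimethylsilyl) ketene acetal of 16 F1, which can be freed from salts and heated on its own (toluene, 110 °C) to the tert-butyldimethylsilyl ester of 19 carrying an N-silyl amide F2. Mild hydrolysis (AcOH, THF, H2O) then gives 19.

**Step 7.** Facial selectivity at C1 may erode. The catalyst and the C6 amide select one face, while the C5 alkenyl group, through the chair-like axial trajectory usual for six-ring acceptors, favours the other. The C6–H of 12 is also acidic enough for base-promoted opening of the lactone across C6–C5.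

The fallback sets out from 15, uses 1, 4 and 8, and returns at 16; it sets C1 before any ring bias exists.
- Commercial 5,6-dihydro-2H-pyran-2-one takes up 15 under [Rh(OH)((S)-BINAP)]2 catalysis, where the catalyst alone decides the face, to give (4S)-4-[(1E)-hept-1-en-1-yl]oxan-2-one F3.
- Saponification (LiOH) and silylation of both oxygens (tert-butyldimethylsilyl chloride, imidazole) give tert-butyl(dimethyl)silyl (3S,4E)-3-(2-{[tert-butyl(dimethyl)silyl]oxy}ethyl)dec-4-enoate F4.
- Selective cleavage of its silyl ester (K2CO3, aqueous MeOH) gives (3S,4E)-3-(2-{[tert-butyl(dimethyl)silyl]oxy}ethyl)dec-4-enoic acid F5.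
- N-Acylation of 1 with F5 (pivaloyl chloride, Et3N, LiCl, THF) gives (4R)-4-benzyl-3-[(3S,4E)-3-(2-{[tert-butyl(dimethyl)silyl]oxy}ethyl)dec-4-enoyl]-1,3-oxazolidin-2-one F6.
- The boron aldol with 4 under the conditions of step 2 (auxiliary control, syn) gives (4R)-4-benzyl-3-[(2R,3R,4E)-3-(2-{[tert-butyl(dimethyl)silyl]oxy}ethyl)-2-[(1S,2E)-1-hydroxyoct-2-en-1-yl]dec-4-enoyl]-1,3-oxazolidin-2-one F7.
- Aminolysis with 8 as in step 3 gives (2R,3R,4E)-3-(2-{[tert-butyl(dimethyl)silyl]oxy}ethyl)-2-[(1S,2E)-1-hydroxyoct-2-en-1-yl]-N-(2-methylpropyl)dec-4-enamide F8.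
- HF·pyridine frees (2R,3R,4E)-3-(2-hydroxyethyl)-2-[(1S,2E)-1-hydroxyoct-2-en-1-yl]-N-(2-methylpropyl)dec-4-enamide F9.
- TEMPO with PhI(OAc)2 oxidises the primary alcohol selectively and closes the δ-lactone 16.

**Step 3.** Retro-aldol cleavage, or drift of the α-vinyl double bond into conjugation, may compete on the aluminium alkoxide, because the α-carbon is both allylic and next to the imide carbonyl.

The fallback sets out from 7 and returns at 9. Peroxide hydrolysis (LiOH, H2O2, THF/H2O, 0 °C) removes the auxiliary to give (2R,3S,4E)-2-ethenyl-3-hydroxydec-4-enoic acid F10, which is coupled with 8 under the carbodiimide conditions of step 9.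

**Step 9.** Activation of the doubly flanked C2 acid may be slow enough for epimerisation at C2, or for base-induced isomerisation at the allylic C6.

The fallback sets out from 19 and returns at 20. It uses the cis-1,3 relationship of the acid and the C6 amide: 1,1′-carbonyldiimidazole followed by catalytic DBU (THF, 50 °C) should close the bicyclic imide 9-[(1E)-hept-1-en-1-yl]-3-(2-methylpropyl)-8-pentyl-3-azabicyclo[3.3.1]non-6-ene-2,4-dione F11 (ring stereocentres as in 19), in which both α-carbons are bridgeheads and enolisation is hindered. Opening with neat 8 at 60 °C gives 20 whichever carbonyl is attacked.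

## Further compounds

F1 | step 8 | bis(tert-butyldimethylsilyl) ketene acetal of 16 (O-silyl ketene acetal and N-silyl amide, stereocentres as in 16) | CCCCC/C=C/[C@H]1C=C(O[Si](C)(C)C(C)(C)C)O[C@@H](/C=C/CCCCC)[C@@H]1C(=O)N(CC(C)C)[Si](C)(C)C(C)(C)C
F2 | step 8 | tert-butyldimethylsilyl ester of 19 with N-tert-butyldimethylsilyl amide | CCCCC/C=C/[C@H]1[C@H](C(=O)O[Si](C)(C)C(C)(C)C)[C@H](CCCCC)C=C[C@@H]1C(=O)N(CC(C)C)[Si](C)(C)C(C)(C)C
F3 | step 7 | (4S)-4-[(1E)-hept-1-en-1-yl]oxan-2-one | CCCCC/C=C/[C@H]1CCOC(=O)C1
F4 | step 7 | tert-butyl(dimethyl)silyl (3S,4E)-3-(2-{[tert-butyl(dimethyl)silyl]oxy}ethyl)dec-4-enoate | CCCCC/C=C/[C@H](CC(=O)O[Si](C)(C)C(C)(C)C)CCO[Si](C)(C)C(C)(C)C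
F5 | step 7 | (3S,4E)-3-(2-{[tert-butyl(dimethyl)silyl]oxy}ethyl)dec-4-enoic acid | CCCCC/C=C/[C@H](CC(=O)O)CCO[Si](C)(C)C(C)(C)C
F6 | step 7 | (4R)-4-benzyl-3-[(3S,4E)-3-(2-{[tert-butyl(dimethyl)silyl]oxy}ethyl)dec-4-enoyl]-1,3-oxazolidin-2-one | CCCCC/C=C/[C@H](CC(=O)N1[C@H](Cc2ccccc2)COC1=O)CCO[Si](C)(C)C(C)(C)C
F7 | step 7 | (4R)-4-benzyl-3-[(2R,3R,4E)-3-(2-{[tert-butyl(dimethyl)silyl]oxy}ethyl)-2-[(1S,2E)-1-hydroxyoct-2-en-1-yl]dec-4-enoyl]-1,3-oxazolidin-2-one | CCCCC/C=C/[C@@H](CCO[Si](C)(C)C(C)(C)C)[C@@H](C(=O)N1[C@H](Cc2ccccc2)COC1=O)[C@@H](O)/C=C/CCCCC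
F8 | step 7 | (2R,3R,4E)-3-(2-{[tert-butyl(dimethyl)silyl]oxy}ethyl)-2-[(1S,2E)-1-hydroxyoct-2-en-1-yl]-N-(2-methylpropyl)dec-4-enamide | CCCCC/C=C/[C@@H](CCO[Si](C)(C)C(C)(C)C)[C@@H](C(=O)NCC(C)C)[C@@H](O)/C=C/CCCCC
F9 | step 7 | (2R,3R,4E)-3-(2-hydroxyethyl)-2-[(1S,2E)-1-hydroxyoct-2-en-1-yl]-N-(2-methylpropyl)dec-4-enamide | CCCCC/C=C/[C@@H](CCO)[C@@H](C(=O)NCC(C)C)[C@@H](O)/C=C/CCCCC
F10 | step 3 | (2R,3S,4E)-2-ethenyl-3-hydroxydec-4-enoic acid | C=C[C@@H](C(=O)O)[C@@H](O)/C=C/CCCCC
F11 | step 9 | 9-[(1E)-hept-1-en-1-yl]-3-(2-methylpropyl)-8-pentyl-3-azabicyclo[3.3.1]non-6-ene-2,4-dione (ring stereocentres as in 19) | CCCCC/C=C/[C@H]1[C@H]2[C@H](CCCCC)C=C[C@@H]1C(=O)N(CC(C)C)C2=O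
A1 | alternative 1 | dimethyl (1R,2R,3S,6R)-2-[(1E)-hept-1-en-1-yl]-6-pentylcyclohex-4-ene-1,3-dicarboxylate | CCCCC/C=C/[C@H]1[C@H](C(=O)OC)[C@H](CCCCC)C=C[C@@H]1C(=O)OC
A2 | alternative 1 | methyl cis-4-(1-methoxy-1-oxo-3-pentylpent-4-en-2-yl)cyclobut-2-ene-1-carboxylate (configuration as in the SMILES) | C=C[C@@H](CCCCC)[C@@H](C(=O)OC)[C@@H]1C=C[C@@H]1C(=O)OC
A3 | alternative 1 | hept-1-ene | C=CCCCCC
A4 | alternative 2 | dimethyl 6-[(1E)-hept-1-en-1-yl]-5-[(2-methylpropyl)carbamoyl]-4-pentylcyclohex-2-ene-1,1-dicarboxylate (configuration as in the SMILES) | CCCCC/C=C/[C@H]1[C@H](C(=O)NCC(C)C)[C@H](CCCCC)C=CC1(C(=O)OC)C(=O)OC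
A5 | alternative 2 | dimethyl 2-[(6E)-5-[(methoxycarbonyl)oxy]-4-[(2-methylpropyl)carbamoyl]-3-pentyldodec-6-en-1-ylidene]propanedioate (configuration as in the SMILES) | CCCCC/C=C/[C@H](OC(=O)OC)[C@H](C(=O)NCC(C)C)[C@H](CCCCC)CC=C(C(=O)OC)C(=O)OC
A6 | alternative 3 | ethyl 6-[(1E)-hept-1-en-1-yl]-5-[(2-methylpropyl)carbamoyl]-4-pentylcyclohex-2-ene-1-carboxylate (configuration as in the SMILES) | CCCCC/C=C/[C@H]1[C@H](C(=O)NCC(C)C)[C@H](CCCCC)C=C[C@@H]1C(=O)OCC
A7 | alternative 3 | ethyl (6Z)-3-[(1E)-hept-1-en-1-yl]-7-iodo-4-[(2-methylpropyl)carbamoyl]-5-pentylhept-6-enoate (configuration as in the SMILES) | CCCCC/C=C/[C@H](CC(=O)OCC)[C@H](C(=O)NCC(C)C)[C@H](CCCCC)/C=C\I
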